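## The problem

Compound 26 is a diaryl ether. C8 of a 6-hydroxy-3-pentylisocoumarin (ring A the benzenoid ring, ring C the pyranone) is bound through oxygen to C5' of a 2,4-dihydroxy-6-pentylbenzoic acid (ring B). The ether oxygen is crowded on both sides: C8 is peri to the lactone carbonyl C1, and C5' lies between the C4' hydroxyl and the C6' pentyl chain. Joining two finished arenes would therefore ask a chelated, weakly nucleophilic phenol to attack a di-ortho-substituted, electron-rich aryl halide. The target has no stereocentre and no stereogenic double bond. The only stereochemical elements on the way (one racemic sp3 carbon and one alkene geometry in the open-chain precursor of ring B) are transient and control nothing in the product. Ring B is hexasubstituted, and its parent resorcinol has two unlike free positions, so the carboxyl group must be steered to C1' and kept from C3'. The sensitive groups are the β-resorcylic acid (loses CO2 on heating or in strong acid), the enol lactone of ring C (opened by alkoxide, hydroxide or amines, with a C3=C4 bond that can be hydrogenated) and three free phenols. The enabling feature is the pattern of ring B: the hydroxylated carbon C4' stands between a CH (C3') and the ether carbon C5', with a second oxygen on C2'. That is the pattern obtained when CO is inserted between the two ends of a 3-acyloxy-1,4-enyne whose acyloxy group has moved to the neighbouring carbon, so the ether oxygen can be placed on an unhindered alkene carbon before ring B exists.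

## Retrosynthesis

**26 to 25 (O–benzyl bond at C6).** The last operation is removal of one benzyl ether from 25. Benzyl is kept on the C6 oxygen to the end because it keeps ring A less nucleophilic than ring B during the functionalisation of C1'. BCl3 with a cation scavenger at low temperature is preferred to hydrogenolysis, which could saturate C3=C4. The forward step must spare the lactone, the diaryl ether and the acid.

**25 to 24 to 22 (the C1'–carboxyl bond).** The carboxyl carbon is cut from C1' of resorcinol 22 and introduced as a formyl group (aldehyde 24), which is then oxidised. Direct carboxylation of 22 with CH3OMgOCO2CH3 (Kolbe–Schmitt type) would be one step shorter. It is not chosen because C3', flanked by both hydroxyls, is a competing site for a chelation-driven carboxylation. Electrophilic formylation of 5-alkylresorcinols reliably goes para to one hydroxyl and ortho to the other, which here is C1'. The forward steps must leave ring A untouched and must oxidise an aldehyde beside two free phenols.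

**22 to 21 to 17 + 18 (bonds C3'–C4' and C4'–C5'; ring B).** Acetate cleavage links 22 to the monoacetate 21. In 21 the free hydroxyl carbon C4' is the carbon of CO (18) and the acetate on C2' is the migrated ester of the enyne 17. Cutting here replaces a hexasubstituted benzene by an open chain whose substituents are set by simple carbonyl chemistry. It also moves the hard ether bond from a di-ortho-substituted arene carbon to a vinylic CH. Cutting the ether bond of 22 directly would lead back to a hindered Ullmann coupling. The forward reaction must give the 1,2- and not the 1,3-acyloxy shift, must take up CO faster than it cyclises without it, and must not ionise the allylic acetate.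

**17 to 14 + 15 (bond C1'–C2').** The propargylic acetate comes from the enal 14 and ethynylmagnesium bromide 15, with acetylation in the same flask. A terminal alkyne is wanted because it directs the 1,2-shift. The precursor 14 has no stereocentre and one fewer functional group. The forward step must add to the aldehyde in the presence of the lactone and must avoid acid, because the product is a vinylogous acylal.

**14 to 9 + 13 (the C5'–O bond).** The aryl enol ether is cut at the vinylic C–O bond into the isocoumarin phenol 9 and the enol tosylate 13 of 2-pentylmalonaldehyde. Addition–elimination on a β-sulfonyloxy enal forms this bond at an unhindered sp2 carbon activated by the formyl group. That is far easier than any arene–oxygen coupling at C5'. The forward step must deliver the E isomer with the aryloxy group trans to the formyl group, which is the thermodynamic one.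

**13 to 12 to 10.** The tosylate 13 comes from 2-pentylmalonaldehyde 12, and 12 from 1,1-dimethoxyheptane 10 by C-formylation at the α-carbon. The seven carbons of heptanal become C6' with its pentyl chain and C5'. The formyl carbon becomes C1'.

**9 to 8 to 7 to 4 + 2; 4 to 3; 2 to 1.** The free 8-hydroxyl of 9 is exposed by chelation-controlled removal of the peri benzyl group of 8. The lactone ring C of 8 is cut at O2–C1 back to the keto ester 7. Compound 7 is cut at C4–C3 into the lateral anion of the toluate 4 and the Weinreb amide 2. Compound 4 is the dibenzyl ether of methyl orsellinate 3, and 2 is made from hexanoyl chloride 1. Two benzyl groups are used in place of selective protection because the lateral metalation needs both phenols masked and the peri one can be removed selectively later.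

## Roads not taken

**Alternative 1:** ring B is opened at C1'–C6' and C2'–C3' into the α-aryloxy enone (Z)-3-(2-bromo-5-methoxyphenoxy)non-3-en-2-one A1 and dibenzyl malonate A2. In the forward step the malonate anion adds to C4 of A1 and the methyl ketone enolate closes onto one ester. This gives benzyl 5-(2-bromo-5-methoxyphenoxy)-2-hydroxy-4-oxo-6-pentylcyclohex-2-ene-1-carboxylate A3, which must then be dehydrogenated to the resorcylate.
- Merits: this is the classical Michael–Claisen entry to 6-alkyl-β-resorcylates. It needs no precious metal and no CO pressure. Like the chosen plan it forms the ether bond before ring B exists. It brings the C1' carboxyl in as an ester from the start, and in that respect it is better: the chosen plan spends two steps (formylation, oxidation) on that carbon.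
- Weak points: the α-aryloxy group lowers the electrophilicity of the enone β-carbon. A3 must be oxidised (halogen-based aromatisation) beside an electron-rich aryl ether and a benzyl ester. Ring A is only a bromoanisole at this stage. The bromide must become the lactone carbonyl, C4a has no handle for the C3–C4 unit and would need a directed C–H annulation, and the C6 methyl ether has to be cleaved with a boron trihalide at the very end next to the resorcylic acid.
- Comparison: the chosen plan finishes the isocoumarin first by well-tried lateral-anion chemistry and ends with one mild debenzylation.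

**Alternative 2:** ring A is cut at C4a–C5 and C8–C8a. The forward step is a cycloaddition of the 4-benzyloxy-6-aryloxy-2-pyrone A4 across the ester-bearing triple bond of methyl deca-2,4-diynoate A6, followed by loss of CO2. A4 is made from the ring B phenol benzyl 2,4-bis(benzyloxy)-5-hydroxy-6-pentylbenzoate A5. The product is methyl 4-(benzyloxy)-2-{4,6-bis(benzyloxy)-3-[(benzyloxy)carbonyl]-2-pentylphenoxy}-6-(hept-1-yn-1-yl)benzoate A7.
- Merits: the route is convergent and the key step is thermal and metal-free. Both donors of A4 polarise the diene towards C3, which matches the ynoate, so the regiochemistry should be right. A7 is an ortho-alkynylbenzoate set up for 6-endo lactonisation to the 3-pentylisocoumarin. In convergence this road is better than the chosen one.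
- Weak points: A5 is a fully substituted phenol whose own regioselective synthesis (oxygenation of C5' between an ether and a pentyl group) is a multi-step problem. Its attachment to C6 of a pyrone again asks a flanked phenol to act as nucleophile. The conjugated diyne offers a second triple bond and polymerisation pathways at the temperatures such cycloadditions need.
- Comparison: the chosen plan uses pressurised CO and a rhodium catalyst, but it never has to make or use a hindered ring B phenol.

**Alternative 3:** both pentyl chains are cut off. The forward step is a double Negishi coupling of the 3-chloro-6'-bromo diaryl ether benzyl 6-bromo-5-[(3-chloro-6-methoxy-1-oxo-1H-isochromen-8-yl)oxy]-2,4-dimethoxybenzoate A8 with pentylzinc bromide A9 under Pd(OAc)2 and CPhos. The product is benzyl 2,4-dimethoxy-5-(6-methoxy-3-pentylisocoumarin-8-yloxy)-6-pentylbenzoate A10.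
- Merits: both chains are installed in one late operation, and analogues with other chains would be easy. For analogue work this road is clearly better.
- Weak points: A8 already contains the diaryl ether, so the hardest bond of the molecule is deferred to an Ullmann or SNAr union of two hindered partners. The C6' bromide lies between an aryloxy group and an ester, which slows oxidative addition and favours reduction. The 3-chloroisocoumarin is an acylal-like electrophile that an organozinc reagent could also open. Three methyl ethers must be cleaved at the end under conditions that endanger the β-resorcylic acid.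
- Comparison: the chosen plan is longer on paper, but it solves the ether problem where it is easiest and needs only one late deprotection.

Key step: step 10

Assumptions: 1,1-dimethoxyheptane (heptanal dimethyl acetal) and ethynylmagnesium bromide (THF solution) are taken as commercial. The target has no stereocentre; 17 is used as the racemate and its stereocentre disappears in step 10.

## Route

Step 1
Reactants: 1 hexanoyl chloride
Product: 2 N-methoxy-N-methylhexanamide
Conditions: MeNHOMe·HCl (1.1 equiv), Et3N (2.3 equiv), CH2Cl2, 0 °C to rt
Reagents that add atoms: N,O-dimethylhydroxylamine hydrochloride, CNOC.Cl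
Why: Acylation of the hydroxylamine by the acid chloride (Weinreb amide formation) is a standard amide-bond formation.

Step 2
Reactants: 3 methyl orsellinate (methyl 2,4-dihydroxy-6-methylbenzoate)
Product: 4 methyl 2,4-bis(benzyloxy)-6-methylbenzoate
Conditions: BnBr (2.5 equiv), K2CO3 (3 equiv), DMF, 60 °C
Reagents that add atoms: benzyl bromide, BrCc1ccccc1
Why: Williamson ether synthesis; heating in DMF is needed only for the chelated 2-hydroxyl, and the hindered methyl ester is untouched.

Step 3
Reactants: 4 methyl 2,4-bis(benzyloxy)-6-methylbenzoate; 2 N-methoxy-N-methylhexanamide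
Product: 7 methyl 2,4-bis(benzyloxy)-6-(2-oxoheptyl)benzoate, via benzylic lithium species 5 (not isolated), via lithium hemiaminal adduct 6 (not isolated)
Conditions: LiN(i-Pr)2 (1.15 equiv), THF, −78 °C; then 2 (1.3 equiv), −78 to −40 °C; aq. NH4Cl
Reagents that add atoms: none
Why: Lateral lithiation of an ortho-toluate gives the ester-stabilised benzylic anion 5, which is shielded from self-condensation by its two ortho substituents. Acylation by the Weinreb amide stops at the chelated adduct 6, so the ketone appears only on quench and cannot be attacked twice.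

Step 4
Reactants: 7 methyl 2,4-bis(benzyloxy)-6-(2-oxoheptyl)benzoate
Product: 8 6,8-bis(benzyloxy)-3-pentyl-1H-isochromen-1-one (6,8-bis(benzyloxy)-3-pentylisocoumarin)
Conditions: p-TsOH·H2O (10 mol %), toluene, reflux, 4 Å molecular sieves in the return line
Reagents that add atoms: none
Why: Acid-catalysed enol lactonisation: the enol oxygen of the benzylic ketone attacks the neighbouring ester and methanol is removed, which drives formation of the conjugated isocoumarin.

Step 5
Reactants: 8 6,8-bis(benzyloxy)-3-pentyl-1H-isochromen-1-one
Product: 9 6-(benzyloxy)-8-hydroxy-3-pentyl-1H-isochromen-1-one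
Conditions: BCl3 (1.1 equiv), CH2Cl2, −78 °C; aq. NaHCO3
Reagents that add atoms: none
Why: Chelation-controlled ether cleavage: BCl3 binds between the lactone carbonyl and the peri oxygen, so with one equivalent at low temperature only the 8-benzyl group is lost and the unchelated 6-benzyl ether stays.

Step 6
Reactants: 10 1,1-dimethoxyheptane
Product: 12 2-pentylpropanedial (2-pentylmalonaldehyde, present largely as the enol 3-hydroxy-2-pentylprop-2-enal), via (E)-3-(dimethylamino)-2-pentylprop-2-enal 11 (not isolated)
Conditions: POCl3 (2.2 equiv), DMF, 0 to 70 °C; then aq. NaOH, 80 °C; then HCl to pH 3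
Reagents that add atoms: N,N-dimethylformamide, CN(C)C=O; water, O
Why: Vilsmeier–Haack–Arnold formylation: the acetal loses methanol to the enol ether, which is C-formylated at the former α-carbon. Hydroxide then hydrolyses the vinylogous formamide 11 to the malonaldehyde enolate, which is set free on acidification.

Step 7
Reactants: 12 2-pentylpropanedial
Product: 13 (E)-2-formylhept-1-en-1-yl 4-methylbenzenesulfonate (any Z isomer converges in step 8)
Conditions: TsCl (1.1 equiv), Et3N (1.5 equiv), CH2Cl2, 0 °C; used without long storage
Reagents that add atoms: p-toluenesulfonyl chloride, Cc1ccc(S(=O)(=O)Cl)cc1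
Why: O-sulfonylation of the enol of a 1,3-dicarbonyl compound; the two carbonyl groups are equivalent, so there is no regiochemical question.

Step 8
Reactants: 9 6-(benzyloxy)-8-hydroxy-3-pentyl-1H-isochromen-1-one; 13 (E)-2-formylhept-1-en-1-yl 4-methylbenzenesulfonate
Product: 14 (E)-3-{[6-(benzyloxy)-1-oxo-3-pentyl-1H-isochromen-8-yl]oxy}-2-pentylprop-2-enal
Conditions: Cs2CO3 (1.5 equiv), DMF, 0 °C to rt
Reagents that add atoms: none
Why: Nucleophilic vinylic substitution by addition–elimination on a β-sulfonyloxy enal (a vinylogous mixed anhydride). The enolate intermediate rotates freely, so the thermodynamic E isomer, with the aryloxy group trans to the formyl group, should form from either isomer of 13.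

Step 9
Reactants: 14 (E)-3-{[6-(benzyloxy)-1-oxo-3-pentyl-1H-isochromen-8-yl]oxy}-2-pentylprop-2-enal; 15 ethynylmagnesium bromide
Product: 17 rac-(E)-1-{[6-(benzyloxy)-1-oxo-3-pentyl-1H-isochromen-8-yl]oxy}-2-pentylpent-1-en-4-yn-3-yl acetate, via bromomagnesium alkoxide 16 (not isolated)
Conditions: HC≡CMgBr (1.3 equiv), THF, −78 to −30 °C; then Ac2O (3 equiv), DMAP (10 mol %), −30 to 0 °C; aq. NaHCO3; chromatography on Et3N-deactivated silica
Reagents that add atoms: acetic anhydride, CC(=O)OC(C)=O
Why: 1,2-Addition of an alkynyl Grignard reagent to the aldehyde, which is far more electrophilic than the donor-substituted, conjugated lactone at low temperature. The alkoxide 16 is acetylated in the flask so that the acid-labile allylic alcohol is never handled. The new stereocentre is racemic and is erased in step 10.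

Step 10
Reactants: 17 rac-(E)-1-{[6-(benzyloxy)-1-oxo-3-pentyl-1H-isochromen-8-yl]oxy}-2-pentylpent-1-en-4-yn-3-yl acetate; 18 carbon monoxide
Product: 21 4-{[6-(benzyloxy)-1-oxo-3-pentyl-1H-isochromen-8-yl]oxy}-3-hydroxy-5-pentylphenyl acetate, via dienylketene 19 (not isolated), via cyclohexadienone 20 (not isolated)
Conditions: [RhCl(CO)2]2 (5 mol %), CO (10 atm), CH2Cl2, 60 °C
Reagents that add atoms: none
Why: Monovalent rhodium activates the terminal alkyne, and the acetate carbonyl oxygen attacks the internal alkyne carbon, so the ester shifts 1,2 onto C2' and leaves a rhodium-bound vinylcarbene at C3' with a new C1'=C2' double bond. CO inserts into the carbene to form the C3'–C4' bond and the dienylketene 19. The ketene carbon C4' then closes onto the aryloxy-bearing alkene carbon C5' by a thermal, disrotatory 6π-electrocyclisation (equivalently, reductive elimination from a rhodacycle) to give dienone 20, which tautomerises to phenol 21. The closest known reaction is the [RhCl(CO)2]2-catalysed carbonylative benzannulation of 3-acyloxy-1,4-enynes with CO to resorcinol monoesters; an acyclic aryl enol ether at the alkene terminus is a new substituent within that substrate class. No stereocentre remains: the sp3 carbon of 17 and the transient one of 20 both become arene carbons. The step needs the 1,2- over the 1,3-acyloxy shift, which the unsubstituted alkyne terminus secures and which fixes the acetate on C2' and the CO-derived hydroxyl on C4'. It also needs CO uptake to outrun five-ring closure of the carbene, which the CO pressure favours. The E geometry of 17 puts the aryloxy group on the outside of the triene terminus, where it does not hinder ring closure. The enol ether oxygen is a weak donor because its aryl group is conjugated to the lactone carbonyl, which should limit ionisation of the acetate, and the electron-rich terminus matches the electrophilic ketene.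

Step 11
Reactants: 21 4-{[6-(benzyloxy)-1-oxo-3-pentyl-1H-isochromen-8-yl]oxy}-3-hydroxy-5-pentylphenyl acetate
Product: 22 6-(benzyloxy)-8-(2,4-dihydroxy-6-pentylphenoxy)-3-pentyl-1H-isochromen-1-one
Conditions: K2CO3 (0.3 equiv), MeOH–THF, 0 °C, short reaction time; pH 5 buffer
Reagents that add atoms: none
Why: Base-catalysed methanolysis of an aryl acetate, which is much faster than opening of the hindered lactone, whose carbonyl is deactivated by the ortho and para oxygen donors of ring A.

Step 12
Reactants: 22 6-(benzyloxy)-8-(2,4-dihydroxy-6-pentylphenoxy)-3-pentyl-1H-isochromen-1-one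
Product: 24 5-{[6-(benzyloxy)-1-oxo-3-pentyl-1H-isochromen-8-yl]oxy}-2,4-dihydroxy-6-pentylbenzaldehyde (formyl group on C1'), via aryl iminium chloride 23 (not isolated)
Conditions: POCl3 (1.5 equiv), DMF, MeCN, 0 °C to rt; then aq. NaOAc, 40 °C
Reagents that add atoms: N,N-dimethylformamide, CN(C)C=O; water, O
Why: Vilsmeier–Haack formylation of a resorcinol goes para to one hydroxyl and ortho to the other, here C1', as with other 5-alkylresorcinols, and not at C3' between the two hydroxyls. Ring A carries only ether donors and an acyl group and is much less reactive.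

Step 13
Reactants: 24 5-{[6-(benzyloxy)-1-oxo-3-pentyl-1H-isochromen-8-yl]oxy}-2,4-dihydroxy-6-pentylbenzaldehyde
Product: 25 5-{[6-(benzyloxy)-1-oxo-3-pentyl-1H-isochromen-8-yl]oxy}-2,4-dihydroxy-6-pentylbenzoic acid
Conditions: NaClO2 (3 equiv), NaH2PO4 (4 equiv), 2-methyl-2-butene (20 equiv), t-BuOH–THF–H2O, 0 °C to rt
Reagents that add atoms: sodium chlorite, [Na+].[O-]Cl=O
Why: Pinnick oxidation converts the aldehyde into the acid under buffered, nearly neutral conditions that the lactone and ethers tolerate. The large excess of alkene traps the hypochlorous acid before it can chlorinate the resorcinol ring.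

Step 14
Reactants: 25 5-{[6-(benzyloxy)-1-oxo-3-pentyl-1H-isochromen-8-yl]oxy}-2,4-dihydroxy-6-pentylbenzoic acid
Product: 26 2,4-dihydroxy-5-[(6-hydroxy-1-oxo-3-pentyl-1H-isochromen-8-yl)oxy]-6-pentylbenzoic acid (target)
Conditions: BCl3 (4 equiv), C6HMe5 (5 equiv), CH2Cl2, −78 °C; MeOH, then cold aqueous work-up
Reagents that add atoms: none
Why: Lewis-acid debenzylation of an aryl benzyl ether with pentamethylbenzene as a non-basic cation scavenger. The low temperature spares the diaryl ether, the lactone and the resorcylic acid, and no hydrogen is present to reduce C3=C4.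

## Compound list

1 | hexanoyl chloride | CCCCCC(=O)Cl | starting material
2 | N-methoxy-N-methylhexanamide | CCCCCC(=O)N(C)OC | intermediate
3 | methyl orsellinate (methyl 2,4-dihydroxy-6-methylbenzoate) | COC(=O)c1c(C)cc(O)cc1O | starting material
4 | methyl 2,4-bis(benzyloxy)-6-methylbenzoate | COC(=O)c1c(C)cc(OCc2ccccc2)cc1OCc1ccccc1 | intermediate
5 | [3,5-bis(benzyloxy)-2-(methoxycarbonyl)phenyl]methyllithium (not isolated) | [Li]Cc1cc(OCc2ccccc2)cc(OCc2ccccc2)c1C(=O)OC | intermediate
6 | lithium alkoxide of the N-methoxy-N-methyl hemiaminal from 5 and 2 (not isolated) | CCCCCC(O[Li])(Cc1cc(OCc2ccccc2)cc(OCc2ccccc2)c1C(=O)OC)N(C)OC | intermediate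
7 | methyl 2,4-bis(benzyloxy)-6-(2-oxoheptyl)benzoate | CCCCCC(=O)Cc1cc(OCc2ccccc2)cc(OCc2ccccc2)c1C(=O)OC | intermediate
8 | 6,8-bis(benzyloxy)-3-pentyl-1H-isochromen-1-one | CCCCCc1cc2cc(OCc3ccccc3)cc(OCc3ccccc3)c2c(=O)o1 | intermediate
9 | 6-(benzyloxy)-8-hydroxy-3-pentyl-1H-isochromen-1-one | CCCCCc1cc2cc(OCc3ccccc3)cc(O)c2c(=O)o1 | intermediate
10 | 1,1-dimethoxyheptane | CCCCCCC(OC)OC | starting material
11 | (E)-3-(dimethylamino)-2-pentylprop-2-enal (not isolated) | CCCCC/C(C=O)=C\N(C)C | intermediate
12 | 2-pentylpropanedial (2-pentylmalonaldehyde) | CCCCCC(C=O)C=O | intermediate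
13 | (E)-2-formylhept-1-en-1-yl 4-methylbenzenesulfonate | CCCCC/C(C=O)=C\OS(=O)(=O)c1ccc(C)cc1 | intermediate
14 | (E)-3-{[6-(benzyloxy)-1-oxo-3-pentyl-1H-isochromen-8-yl]oxy}-2-pentylprop-2-enal | CCCCC/C(C=O)=C\Oc1cc(OCc2ccccc2)cc2cc(CCCCC)oc(=O)c12 | intermediate
15 | ethynylmagnesium bromide | C#C[Mg]Br | starting material
16 | bromomagnesium rac-(E)-1-{[6-(benzyloxy)-1-oxo-3-pentyl-1H-isochromen-8-yl]oxy}-2-pentylpent-1-en-4-yn-3-olate (not isolated) | CCCCCc1cc2cc(OCc3ccccc3)cc(O/C=C(CCCCC)/C(O[Mg]Br)C#C)c2c(=O)o1 | intermediate
17 | rac-(E)-1-{[6-(benzyloxy)-1-oxo-3-pentyl-1H-isochromen-8-yl]oxy}-2-pentylpent-1-en-4-yn-3-yl acetate | CCCCCc1cc2cc(OCc3ccccc3)cc(O/C=C(CCCCC)/C(OC(C)=O)C#C)c2c(=O)o1 | intermediate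
18 | carbon monoxide | [C-]#[O+] | starting material
19 | (3E,5E)-3-acetoxy-6-{[6-(benzyloxy)-1-oxo-3-pentyl-1H-isochromen-8-yl]oxy}-5-pentylhexa-1,3,5-trien-1-one (dienylketene, not isolated) | O=C=C/C(OC(C)=O)=C\C(CCCCC)=C\Oc1cc(OCc2ccccc2)cc2cc(CCCCC)oc(=O)c12 | intermediate
20 | rac-3-acetoxy-6-{[6-(benzyloxy)-1-oxo-3-pentyl-1H-isochromen-8-yl]oxy}-5-pentylcyclohexa-2,4-dien-1-one (not isolated) | CCCCCC1=CC(OC(C)=O)=CC(=O)C1Oc1cc(OCc2ccccc2)cc2cc(CCCCC)oc(=O)c12 | intermediate
21 | 4-{[6-(benzyloxy)-1-oxo-3-pentyl-1H-isochromen-8-yl]oxy}-3-hydroxy-5-pentylphenyl acetate | CCCCCc1cc2cc(OCc3ccccc3)cc(Oc3c(O)cc(OC(C)=O)cc3CCCCC)c2c(=O)o1 | intermediate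
22 | 6-(benzyloxy)-8-(2,4-dihydroxy-6-pentylphenoxy)-3-pentyl-1H-isochromen-1-one | CCCCCc1cc2cc(OCc3ccccc3)cc(Oc3c(O)cc(O)cc3CCCCC)c2c(=O)o1 | intermediate
23 | N-[(5-{[6-(benzyloxy)-1-oxo-3-pentyl-1H-isochromen-8-yl]oxy}-2,4-dihydroxy-6-pentylphenyl)methylidene]-N-methylmethanaminium chloride (not isolated) | CCCCCc1cc2cc(OCc3ccccc3)cc(Oc3c(O)cc(O)c(C=[N+](C)C)c3CCCCC)c2c(=O)o1.[Cl-] | intermediate
24 | 5-{[6-(benzyloxy)-1-oxo-3-pentyl-1H-isochromen-8-yl]oxy}-2,4-dihydroxy-6-pentylbenzaldehyde | CCCCCc1cc2cc(OCc3ccccc3)cc(Oc3c(O)cc(O)c(C=O)c3CCCCC)c2c(=O)o1 | intermediate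
25 | 5-{[6-(benzyloxy)-1-oxo-3-pentyl-1H-isochromen-8-yl]oxy}-2,4-dihydroxy-6-pentylbenzoic acid | CCCCCc1cc2cc(OCc3ccccc3)cc(Oc3c(O)cc(O)c(C(=O)O)c3CCCCC)c2c(=O)o1 | intermediate
26 | 2,4-dihydroxy-5-[(6-hydroxy-1-oxo-3-pentyl-1H-isochromen-8-yl)oxy]-6-pentylbenzoic acid | CCCCCc1cc2cc(O)cc(Oc3c(O)cc(O)c(C(=O)O)c3CCCCC)c2c(=O)o1 | target

## Step count and risks

Total: 14 steps. Longest linear sequence: 11 steps (from 3 through steps 2, 3, 4, 5, 8, 9, 10, 11, 12, 13 and 14).

**Step 10 (key step).** The most likely failure is heterolysis of the C–OAc bond assisted by the enol ether oxygen (17 is a vinylogous acylal and the rhodium chloride is a mild Lewis acid). The other is five-ring closure of the vinylcarbene onto the electron-rich alkene (Rautenstrauch-type) before CO is taken up. Both would consume 17 without forming the arene. The fallback abandons the benzannulation and forms the ether by copper catalysis. It sets out from 9 and returns at 22. Commercial olivetol (5-pentylresorcinol) F1 is converted with MOMCl and i-Pr2NEt into 1,3-bis(methoxymethoxy)-5-pentylbenzene F2. N-iodosuccinimide in MeCN iodinates F2 para to one ether oxygen and next to the pentyl chain to give 2-iodo-1,5-bis(methoxymethoxy)-3-pentylbenzene F3. An Ullmann ether synthesis of F3 with 9 (CuI as copper monoiodide, picolinic acid, K3PO4, DMSO, 100 °C) gives 6-(benzyloxy)-8-[2,4-bis(methoxymethoxy)-6-pentylphenoxy]-3-pentyl-1H-isochromen-1-one F4, and HCl in MeOH–THF frees 22. This coupling is hindered on both partners and is expected to be slow, which is why it is only the reserve.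

**Step 8.** The phenoxide of 9 is chelated and weakly nucleophilic. It may attack sulfur instead of carbon, so that the sulfonyl group is transferred to the phenol and the malonaldehyde enolate is released. The fallback replaces the sulfonate by a leaving group that can only be displaced at carbon. It sets out from 12 and returns at 14. Oxalyl chloride with catalytic DMF in CH2Cl2 converts 12 into (E)-3-chloro-2-pentylprop-2-enal F5, and F5 reacts with 9 and Cs2CO3 in DMF to give 14.

**Step 9.** The Grignard reagent may act as a base or attack the lactone carbonyl, and the product may ionise during acetylation or isolation because the aryloxy group assists loss of the allylic oxygen. The fallback uses a less basic, more oxophilic nucleophile and keeps the alkyne capped. It sets out from 14 and returns at 17. Lithium (trimethylsilyl)acetylide premixed with CeCl3 in THF at −78 °C is added to 14, and Ac2O is added in the same flask to give rac-(E)-1-{[6-(benzyloxy)-1-oxo-3-pentyl-1H-isochromen-8-yl]oxy}-2-pentyl-5-(trimethylsilyl)pent-1-en-4-yn-3-yl acetate F6. n-Bu4NF buffered with AcOH in THF at 0 °C then removes the silyl group to give 17.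

**Step 13.** Hypochlorous acid or chlorine dioxide formed during the oxidation may chlorinate or oxidise the free resorcinol ring, above all at C3', faster than the chelated aldehyde is oxidised. The fallback deactivates ring B before the oxidation. It sets out from 24 and returns at 25. Ac2O and pyridine give 5-{[6-(benzyloxy)-1-oxo-3-pentyl-1H-isochromen-8-yl]oxy}-2,4-diacetoxy-6-pentylbenzaldehyde F7. The same chlorite oxidation gives 5-{[6-(benzyloxy)-1-oxo-3-pentyl-1H-isochromen-8-yl]oxy}-2,4-diacetoxy-6-pentylbenzoic acid F8. K2CO3 in MeOH at 0 °C then removes both acetates to give 25.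

**Step 4.** Lactonisation may stall at the keto ester because the ester is flanked by two ortho substituents, and the acid may begin to cleave benzyl ethers. Loss of the peri benzyl group would only anticipate step 5, but loss of the 6-benzyl group would not be tolerable. The fallback goes through the acid. It sets out from 7 and returns at 8. KOH in aqueous EtOH at reflux gives 2,4-bis(benzyloxy)-6-(2-oxoheptyl)benzoic acid F9, and brief heating in Ac2O cyclodehydrates F9 to 8.

## Further compounds

F1 | step 10 | olivetol (5-pentylbenzene-1,3-diol) | CCCCCc1cc(O)cc(O)c1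
F2 | step 10 | 1,3-bis(methoxymethoxy)-5-pentylbenzene | CCCCCc1cc(OCOC)cc(OCOC)c1
F3 | step 10 | 2-iodo-1,5-bis(methoxymethoxy)-3-pentylbenzene | CCCCCc1cc(OCOC)cc(OCOC)c1I
F4 | step 10 | 6-(benzyloxy)-8-[2,4-bis(methoxymethoxy)-6-pentylphenoxy]-3-pentyl-1H-isochromen-1-one | CCCCCc1cc2cc(OCc3ccccc3)cc(Oc3c(OCOC)cc(OCOC)cc3CCCCC)c2c(=O)o1
F5 | step 8 | (E)-3-chloro-2-pentylprop-2-enal | CCCCC/C(C=O)=C\Cl
F6 | step 9 | rac-(E)-1-{[6-(benzyloxy)-1-oxo-3-pentyl-1H-isochromen-8-yl]oxy}-2-pentyl-5-(trimethylsilyl)pent-1-en-4-yn-3-yl acetate | CCCCCc1cc2cc(OCc3ccccc3)cc(O/C=C(CCCCC)/C(OC(C)=O)C#C[Si](C)(C)C)c2c(=O)o1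
F7 | step 13 | 5-{[6-(benzyloxy)-1-oxo-3-pentyl-1H-isochromen-8-yl]oxy}-2,4-diacetoxy-6-pentylbenzaldehyde | CCCCCc1cc2cc(OCc3ccccc3)cc(Oc3c(OC(C)=O)cc(OC(C)=O)c(C=O)c3CCCCC)c2c(=O)o1
F8 | step 13 | 5-{[6-(benzyloxy)-1-oxo-3-pentyl-1H-isochromen-8-yl]oxy}-2,4-diacetoxy-6-pentylbenzoic acid | CCCCCc1cc2cc(OCc3ccccc3)cc(Oc3c(OC(C)=O)cc(OC(C)=O)c(C(=O)O)c3CCCCC)c2c(=O)o1
F9 | step 4 | 2,4-bis(benzyloxy)-6-(2-oxoheptyl)benzoic acid | CCCCCC(=O)Cc1cc(OCc2ccccc2)cc(OCc2ccccc2)c1C(=O)O
A1 | alternative 1 | (Z)-3-(2-bromo-5-methoxyphenoxy)non-3-en-2-one | CCCCC/C=C(\Oc1cc(OC)ccc1Br)C(C)=O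
A2 | alternative 1 | dibenzyl malonate | O=C(CC(=O)OCc1ccccc1)OCc1ccccc1
A3 | alternative 1 | benzyl 5-(2-bromo-5-methoxyphenoxy)-2-hydroxy-4-oxo-6-pentylcyclohex-2-ene-1-carboxylate (diastereomer mixture) | CCCCCC1C(C(=O)OCc2ccccc2)C(O)=CC(=O)C1Oc1cc(OC)ccc1Br
A4 | alternative 2 | benzyl 2,4-bis(benzyloxy)-5-{[4-(benzyloxy)-2-oxo-2H-pyran-6-yl]oxy}-6-pentylbenzoate | CCCCCc1c(Oc2cc(OCc3ccccc3)cc(=O)o2)c(OCc2ccccc2)cc(OCc2ccccc2)c1C(=O)OCc1ccccc1
A5 | alternative 2 | benzyl 2,4-bis(benzyloxy)-5-hydroxy-6-pentylbenzoate | CCCCCc1c(O)c(OCc2ccccc2)cc(OCc2ccccc2)c1C(=O)OCc1ccccc1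
A6 | alternative 2 | methyl deca-2,4-diynoate | CCCCCC#CC#CC(=O)OC
A7 | alternative 2 | methyl 4-(benzyloxy)-2-{4,6-bis(benzyloxy)-3-[(benzyloxy)carbonyl]-2-pentylphenoxy}-6-(hept-1-yn-1-yl)benzoate | CCCCCC#Cc1cc(OCc2ccccc2)cc(Oc2c(OCc3ccccc3)cc(OCc3ccccc3)c(C(=O)OCc3ccccc3)c2CCCCC)c1C(=O)OC
A8 | alternative 3 | benzyl 6-bromo-5-[(3-chloro-6-methoxy-1-oxo-1H-isochromen-8-yl)oxy]-2,4-dimethoxybenzoate | O=c1oc(Cl)cc2cc(OC)cc(Oc3c(OC)cc(OC)c(C(=O)OCc4ccccc4)c3Br)c12
A9 | alternative 3 | pentylzinc bromide | CCCCC[Zn]Br
A10 | alternative 3 | benzyl 2,4-dimethoxy-5-[(6-methoxy-1-oxo-3-pentyl-1H-isochromen-8-yl)oxy]-6-pentylbenzoate | CCCCCc1cc2cc(OC)cc(Oc3c(OC)cc(OC)c(C(=O)OCc4ccccc4)c3CCCCC)c2c(=O)o1
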